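**The charge.** A charge of partner, 0.0550 M against 0.050 M of substrate, stands in larch, the asked flask, and elm ran earlier with 0.037 M.

in all of them: substrate 0.050 M

|  | partner | temperature | remark | time |
|---|---|---|---|---|
| larch | 0.055 M | 60 °C | the very flask that is asked about, followed so far |  |
| elm | 0.037 M | 66 °C | run made earlier |  |
| flask | 0.0550 M | 60 °C |  | 8.0 d |

- larch (time / d: target / %): 1.25: 16.2; 2.50: 30.2; 4.00: 37.8; 5.00: 41.2; 6.00: 40.4
- elm (time / d: target / %): 0.417: 6.4; 1.25: 21.6; 2.00: 29.3; 3.00: 32.8; 5.00: 36.1

(scatter of a reading: 1 percentage point)

- zeta: change nothing and wait 2.5 d more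
- eta: at 8.0 d add partner, 50.0% of the amount charged, then wait 2.5 d
- alpha: at 8.0 d raise the temperature by 25 K, then wait 2.5 d
- delta: at 8.0 d take out 90% of the target then present, then wait 2.5 d

- target that was removed still counts
- the analysis behind the earlier runs scatters by 1 percentage point, standard deviation
- additions bring no volume worth counting

* target, in percent of the substrate first charged, at 8.0 d
* the remedy with the largest gain of target, or "none" below 2 percentage points (zeta / eta / alpha / delta / none)
* target present, with what was taken out counted in, in percent of the substrate first charged, after zeta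
* target present, with what was taken out counted in, in percent of the substrate first charged, after delta

**Time ladder.** On the lowest rung, the earliest larch reading gives a slope of 0.130 d⁻¹ as a share of the charge. At that pace the 41.2% of larch takes 3.18 d, shorter than the 5.00 d at which it was read. On the next rung, larch moves by 0.8 percentage points between its last readings, less than the scatter of 1 point, so I read a stall. In logarithms, the look at 8.0 d lies 0.401 decades past that filling time, and the further wait adds 0.118 decades. I put larch at 40.8%, the mean of those readings.

**Partner exponent.** Elm reads 36.1% at 5.00 d on 0.037 M of partner, larch reads 41.2% at 5.00 d, and the logarithms of the two ratios give 0.333, about a third. This is the partner exponent, the decades of late target reading per decade of partner charged, an apparent order. Elm also ran hotter, and the exponent swallows that. For eta it gives me 5.9 points, above the margin of 2 points.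

**The forecast.** It says 41.5% (39.5% to 44%) now, 42% after waiting, 42.5% (39.5% to 51%) after removal, and eta as best: “Fresh partner should add about 7 points”.

**The result.** Larch holds 42.1%. The best remedy is alpha at 13 points, against 7.4 points for delta, 3.4 points for eta and 0.56 points for zeta. Waiting ends at 42.7%, removal at 49.5%.

    substrate ⇌ dormant form (K = 4.60, k = 8.97 × 10⁻⁶ s⁻¹, Ea = 123 kJ mol⁻¹, ΔH = −22.0 kJ mol⁻¹)
    partner + intermediate → target (k = 1.70 × 10⁻⁴ M⁻¹ s⁻¹, Ea = 83.0 kJ mol⁻¹)
    target ⇌ isomer of the product (K = 1.27, k = 1.01 × 10⁻⁶ s⁻¹, Ea = 126 kJ mol⁻¹, ΔH = −21.0 kJ mol⁻¹)
    substrate → intermediate (k = 7.94 × 10⁻⁶ s⁻¹, Ea = 106 kJ mol⁻¹)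
    (constants at 60 °C)

On larch, the simulated partner amount 0.0380 M, where the answer has moved 5 points, gets a fall of 4.9 points from the exponent. The neighbour flask, with 0.022 M of partner, should hold 31.0% by the exponent, but it holds 26.0%. Between larch and that neighbour the exponent reads 0.526. In the neighbour flask, 17% of the partner remains, and intermediate, at 31.2%, holds most of the substrate.

The numbers in the tables were computed for substances that don't exist, and the scatter is random.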